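## Analysis of the target

The target is a flavanone: ring A is fused to a dihydropyranone (ring C, atoms O1, C2, C3, C4, C4a, C8a), and C2 carries ring B. Ring A is fully differentiated, with a free hydroxyl at C5 (hydrogen-bonded to the C4 carbonyl), a prenyl group at C6, a methoxy group at C7 and hydrogen at C8. Ring B is a 3,4-dimethoxyphenyl unit with an (E)-geranyl chain at C2′, ortho to the bond to C2. The only stereocentre is C2 (S); it has no partner, but it is benzylic, bound to O1 and β to the ketone, so base or hot acid can open ring C to the 2′-hydroxychalcone and scramble it. Other sensitive elements are three trisubstituted alkenes, of which the C6 prenyl alkene can cyclise onto the neighbouring C5 hydroxyl under acid, and the E geometry of the inner geranyl double bond. The synthesis is hard for three reasons: ring A is pentasubstituted with three different oxygen functions in fixed order, C2 is shielded by an ortho-substituted aryl group, and every bond-forming or reducing step must leave isolated alkenes alone. The strategy rests on C4 being a lone carbonyl carbon between C4a of ring A and the C3–C2 unit that bears ring B, with O1 a phenolic oxygen ortho to C4a. The carbonyl can therefore enter as carbon monoxide between an ortho-iodophenol and an arylacetylene, and the stereocentre can be added afterwards to the flat flavone.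

## Retrosynthetic reasoning

Target 25 to 24. The last bond cut is the O–CH2 bond of a methoxymethyl ether on the C5 oxygen. The C5 oxygen must stay masked until the end so that only one phenol of ring A is free during ring C formation. An acetal is chosen because it survives organolithiums, amine at high temperature and hydride, and because the neighbouring carbonyl makes it leave under dilute acid.

24 to 22. Removing the C2–H and C3–H bonds takes 24 back to flavone 22, which has no stereocentre. C2 is the one labile stereocentre, so it is best created late, by a chiral copper-hydride catalyst that adds hydride to C2 of the enone and ignores isolated alkenes. The forward step must give 1,4-reduction only, the S configuration, and no ring opening of the enolate.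

22 to 11, 19 and 18. Ring C is cut at C4a–C4, C4–C3 and O1–C2. This splits the molecule into the two aryl halves of nearly equal size and the one-carbon unit 19. Cutting elsewhere, for example at C2–C1′, would leave a chromone that still needs an aryl group added to a hindered β-carbon. The forward reaction must insert 19 before the alkyne couples and must close the six-membered ring, not the five-membered one.

11 to 10, 8 and 7. The C–I bond is cut. The iodine lies between two ring oxygens, so it is placed by lithiation between two acetal-type directing groups. The phenol of 7 is therefore turned into the 1-ethoxyethyl acetal 8, which directs metalation together with the methoxymethyl ether and is far more acid-labile than it. This is what allows 10 to be unmasked to 11 without touching the C5 oxygen.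

7 to 6, and 6 to 3 and 4. The ring–prenyl bond is cut. The prenyl carbon lies between the methoxymethyl and methyl ethers, which is the only position of 3 that two coordinating oxygens flank and the bulky silyl ether does not shield. The silyl ether is there to switch off the position between the two "phenolic" oxygens during this first metalation; it is then removed to give 7.

3 to 2 to 1. The two protecting groups are cut back to the symmetric diol 1, in which the methyl ether of the target is already present. The two hydroxyls are equivalent, so the only cost is one statistical monoprotection.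

18 to 17. The alkyne is cut to the aldehyde by a one-carbon homologation. This leaves the geranyl chain untouched and avoids any palladium coupling on ring B.

17 to 12 and 13. The ring–geranyl bond is cut. The carbon concerned lies between the formyl group and a methoxy group of 12, so a temporarily masked aldehyde and the methoxy group together direct metalation there, and copper-mediated allylic substitution on 13 keeps the chain linear and E.

## Alternatives that were turned down

Alternative 1: Here C2 would be set by a sacrificial epoxide. The ortho-fluoroaryl chalcone A2 is epoxidised with hydrogen peroxide under poly-D-leucine catalysis to the trans (αS, βR) epoxide A1. Reductive cleavage of the Cα–O bond and displacement of fluoride by the β-oxygen would then form O1–C8a with C2 unchanged.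
- For it: peptide-catalysed epoxidation of chalcones is a broadly precedented way to fix this kind of centre. On that single point it has more precedent than copper hydride reduction of a hindered flavone.
- Against it: the fluoride sits on a ring with three donor oxygens, so the substitution is activated only by the ortho ketone and needs an alkoxide. That alkoxide belongs to a β-hydroxy ketone, which under the same basic conditions can undergo retro-aldol cleavage or dehydration back to the chalcone, and either path loses the stereocentre. The ketone of A2 is flanked by two ortho substituents and the alkene by the ortho-geranyl aryl group, which are poor conditions for a catalyst that works best on unhindered chalcones. A fluorinated, prenylated ring A ketone must be built, and the oxygen installed at Cα is thrown away.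
- Comparison: about five operations follow fragment assembly (condensation, epoxidation, reductive opening, substitution, unmasking), against three in the chosen route. The chosen route gives up some precedent in the stereochemical step and gains a neutral, convergent ring closure with no base-labile aldol intermediate.

Alternative 2: This is a biomimetic closure of ring A. The dihydropyranone A4, which already carries C2 and a prenylated β-keto ester side chain, is treated with base so that its extended enolate attacks the ester through the pyranone carbon that becomes C4a. This forms C4a–C5 and, after loss of methanol and enolisation, gives the 5,7-dihydroxy flavanone A3.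
- For it: it avoids all regiochemical work on a preformed arene. The ring A pattern follows from the chain, with no silyl or acetal differentiation, and on this point it is stronger than the chosen route, which spends seven steps on ring A.
- Against it: the C2 stereocentre must already exist in A4 and must survive the base that drives the condensation, although its oxygen is β to an enolisable ketone and can be expelled. The polycarbonyl chain can close in other ways (aldol instead of Claisen, O- instead of C-acylation). A3 also has two free hydroxyls, so a selective methylation at the C7 oxygen is still needed on a base-sensitive flavanone. The synthesis of A4 with its stereocentre is long and linear.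
- Comparison: the chosen route pays for its protecting-group work with robust aromatic intermediates, a stereocentre that appears only two steps from the end, and two fragments of similar size.

Alternative 3: Ring C would be built by cycloaddition. Salicylaldehyde A6 is converted by trimethyl orthoformate and a chiral Brønsted acid into an ortho-quinone methide oxocarbenium ion, which adds styrene A7. This forms C3–C4 and O1–C2 and gives the 2,4-cis 4-methoxyflavan A5.
- For it: it forms two ring bonds and sets C2 directly at the sp3 level in one convergent step, so no later reduction of a hindered enone is needed. In this it equals the chosen route in convergence and is stronger in making the stereocentre during ring formation.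
- Against it: the cationic intermediate and the acid meet three trisubstituted alkenes (the prenyl group of A6 and the two of the geranyl chain of A7). These are comparable nucleophiles to the styrene and can also undergo cation–olefin cyclisation, and the acetal on the C5 oxygen is exposed to the same acid. Face selection on an ortho-substituted styrene is uncertain. A5 is at the wrong oxidation level at C4, so hydrolysis of the benzylic ether and oxidation to the ketone must follow in the presence of electron-rich arenes and alkenes.
- Comparison: the chosen route avoids carbocation chemistry near the polyene side chains altogether. It reaches the correct C4 oxidation level in the ring-forming step and needs only one reduction and one unmasking afterwards.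

Key step: step 10

## Assumptions

- (S)-DTBM-SEGPHOS is taken to be the ligand enantiomer that delivers hydride to the Re face of C2 (which gives 2S); if the sense proves opposite, the (R)-ligand is used with no other change.
- The acetal carbon of the 1-ethoxyethyl group (compounds 8–10) is racemic; it is irrelevant because it is removed in step 7.
- 5-Methoxyresorcinol, prenyl bromide, geranyl bromide, veratraldehyde, N,N,N′-trimethylethylenediamine and the Ohira–Bestmann reagent are taken as commercial.

## Route

Step 1
Reactants: 1 5-methoxybenzene-1,3-diol (5-methoxyresorcinol)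
Product: 2 3-methoxy-5-[tri(propan-2-yl)silyloxy]phenol
Conditions: TIPSCl (1.0 equiv), imidazole, DMF, 0 °C → rt; 1 used in slight excess and recovered
Reagents that add atoms: triisopropylsilyl chloride, CC(C)[Si](Cl)(C(C)C)C(C)C
Why: O-silylation of one of two equivalent phenols; the bulky silyl ether slows the second silylation, and unreacted symmetric diol and the bis-ether are easily separated and recycled.

Step 2
Reactants: 2 3-methoxy-5-[tri(propan-2-yl)silyloxy]phenol
Product: 3 [3-methoxy-5-(methoxymethoxy)phenoxy]tri(propan-2-yl)silane
Conditions: MOMCl, i-Pr2NEt, CH2Cl2, 0 °C → rt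
Reagents that add atoms: chloromethyl methyl ether, COCCl
Why: O-alkylation of the remaining phenol (methoxymethyl protection) under amine base, which leaves the aryl silyl ether intact.

Step 3
Reactants: 3 [3-methoxy-5-(methoxymethoxy)phenoxy]tri(propan-2-yl)silane; 4 1-bromo-3-methylbut-2-ene (prenyl bromide)
Product: 6 [3-methoxy-5-(methoxymethoxy)-4-(3-methylbut-2-en-1-yl)phenoxy]tri(propan-2-yl)silane, via aryllithium 5 (not isolated)
Conditions: n-BuLi, THF, 0 °C; CuBr·SMe2, −40 °C; 4, −40 °C → rt
Reagents that add atoms: none
Why: Directed ortho-metalation occurs at the only ring position that lies between two coordinating oxygens (methoxymethoxy and methoxy) and is not shielded by the bulky silyl ether. Transmetalation to monovalent copper makes the allylic substitution on 4 occur at the primary carbon, so the linear prenyl group results.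

Step 4
Reactants: 6 [3-methoxy-5-(methoxymethoxy)-4-(3-methylbut-2-en-1-yl)phenoxy]tri(propan-2-yl)silane
Product: 7 3-methoxy-5-(methoxymethoxy)-4-(3-methylbut-2-en-1-yl)phenol
Conditions: TBAF, THF, 0 °C
Reagents that add atoms: none
Why: Fluoride-induced cleavage of the aryl silyl ether; the acetal and the alkene are inert to fluoride.

Step 5
Reactants: 7 3-methoxy-5-(methoxymethoxy)-4-(3-methylbut-2-en-1-yl)phenol
Product: 8 1-(1-ethoxyethoxy)-3-methoxy-5-(methoxymethoxy)-4-(3-methylbut-2-en-1-yl)benzene
Conditions: ethyl vinyl ether, PPTS (cat.), CH2Cl2, rt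
Reagents that add atoms: ethyl vinyl ether, C=COCC
Why: Acid-catalysed addition of the phenol to the enol ether (acetal formation) under conditions too mild to affect the methoxymethyl ether or the prenyl alkene; the new acetal is a second ortho-directing group that is far more acid-labile than the first.

Step 6
Reactants: 8 1-(1-ethoxyethoxy)-3-methoxy-5-(methoxymethoxy)-4-(3-methylbut-2-en-1-yl)benzene
Product: 10 1-(1-ethoxyethoxy)-2-iodo-5-methoxy-3-(methoxymethoxy)-4-(3-methylbut-2-en-1-yl)benzene, via aryllithium 9 (not isolated)
Conditions: n-BuLi, THF, −20 → 0 °C; I2, THF, −78 °C; aq. Na2S2O3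
Reagents that add atoms: iodine, II
Why: Directed ortho-metalation between the two acetal oxygens, which chelate lithium cooperatively and outrank the methoxy group that flanks the other free position. Short, cold metalation keeps ring lithiation ahead of deprotonation at the benzylic–allylic CH2, and iodinolysis of the aryllithium is faster than any reaction of iodine with the trisubstituted alkene.

Step 7
Reactants: 10 1-(1-ethoxyethoxy)-2-iodo-5-methoxy-3-(methoxymethoxy)-4-(3-methylbut-2-en-1-yl)benzene
Product: 11 2-iodo-5-methoxy-3-(methoxymethoxy)-4-(3-methylbut-2-en-1-yl)phenol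
Conditions: PPTS (cat.), MeOH, rt
Reagents that add atoms: none
Why: Acetal exchange with methanol; the acetaldehyde-derived acetal ionises much more easily than the formaldehyde-derived methoxymethyl ether, so only the former is lost. The liberated hydroxyl is para to the prenyl group and cannot cyclise onto it.

Step 8
Reactants: 12 3,4-dimethoxybenzaldehyde (veratraldehyde); 13 (2E)-1-bromo-3,7-dimethylocta-2,6-diene (geranyl bromide)
Product: 17 2-[(2E)-3,7-dimethylocta-2,6-dien-1-yl]-3,4-dimethoxybenzaldehyde, via lithium α-amino alkoxide 14 (not isolated), via ring-lithiated α-amino alkoxide 15 (not isolated), via geranylated α-amino alkoxide 16 (not isolated)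
Conditions: LiN(Me)CH2CH2NMe2 (from MeNHCH2CH2NMe2 + n-BuLi), THF, −20 °C; n-BuLi (3 equiv), −20 °C; CuBr·SMe2, −78 °C; 13 (excess), −78 → 0 °C; aq. NH4Cl
Reagents that add atoms: none
Why: The lithium amide adds to the aldehyde to give an α-amino alkoxide that protects the carbonyl and, together with the neighbouring methoxy group, directs ortho-lithiation to the carbon between them. Copper-mediated allylic substitution at the primary carbon of 13 keeps the chain linear and E, and aqueous work-up releases the aldehyde.

Step 9
Reactants: 17 2-[(2E)-3,7-dimethylocta-2,6-dien-1-yl]-3,4-dimethoxybenzaldehyde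
Product: 18 2-[(2E)-3,7-dimethylocta-2,6-dien-1-yl]-1-ethynyl-3,4-dimethoxybenzene
Conditions: Ohira–Bestmann reagent, K2CO3, MeOH, 0 °C → rt
Reagents that add atoms: dimethyl (1-diazo-2-oxopropyl)phosphonate (Ohira–Bestmann reagent), COP(=O)(OC)C(=[N+]=[N-])C(C)=O
Why: Seyferth–Gilbert homologation in the Ohira–Bestmann variant: methanolysis frees the diazomethylphosphonate anion, which adds to the non-enolisable aldehyde, loses phosphate to a diazoalkene and, after loss of nitrogen and 1,2-hydrogen shift, gives the terminal alkyne; the mild base does not touch the side-chain alkenes.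

Step 10
Reactants: 11 2-iodo-5-methoxy-3-(methoxymethoxy)-4-(3-methylbut-2-en-1-yl)phenol; 18 2-[(2E)-3,7-dimethylocta-2,6-dien-1-yl]-1-ethynyl-3,4-dimethoxybenzene; 19 carbon monoxide
Product: 22 2-{2-[(2E)-3,7-dimethylocta-2,6-dien-1-yl]-3,4-dimethoxyphenyl}-7-methoxy-5-(methoxymethoxy)-6-(3-methylbut-2-en-1-yl)-4H-chromen-4-one, via ortho-hydroxyaryl ynone 20 (not isolated), via β-diethylamino enone 21 (not isolated)
Conditions: PdCl2(PPh3)2 (5 mol %), 19 (20 bar), Et2NH, 120 °C
Reagents that add atoms: none
Why: Oxidative addition of the C–I bond of 11 to zerovalent palladium (formed from PdCl2(PPh3)2 by amine and alkyne) gives an arylpalladium iodide that inserts 19 to an aroylpalladium species; amine-assisted transfer of the acetylide of 18 and reductive elimination form C4a–C4 and C4–C3 in ynone 20. Diethylamine then adds to the ynone to give enaminone 21, and the phenol oxygen attacks the same β-carbon in a 6-endo addition–elimination that expels the amine, forms O1–C2 and closes ring C as the pyran-4-one of 22. The closest known reaction type is the palladium-catalysed carbonylative annulation of ortho-iodophenols with terminal arylacetylenes in a secondary amine, which gives flavones. No stereocentre is formed. Three selectivities are needed: insertion of 19 before alkyne coupling (otherwise a 2-arylbenzofuran forms), six- over five-membered closure (flavone over aurone), and alkyne coupling over amide formation at the aroylpalladium stage. The first is secured by the pressure of 19, the absence of a copper co-catalyst and the ready carbonylation of an electron-rich, doubly ortho-substituted arylpalladium; the second by passing through enaminone 21, whose β-carbon is the only electrophilic site offered to the phenol; the third by the two ortho oxygens that shield the aroyl carbon from the amine. The trisubstituted alkenes of the prenyl and geranyl chains do not insert into palladium–carbon bonds under these conditions, and the methoxymethyl ether is stable to hot amine.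

Step 11
Reactants: 22 2-{2-[(2E)-3,7-dimethylocta-2,6-dien-1-yl]-3,4-dimethoxyphenyl}-7-methoxy-5-(methoxymethoxy)-6-(3-methylbut-2-en-1-yl)-4H-chromen-4-one
Product: 24 (2S)-2-{2-[(2E)-3,7-dimethylocta-2,6-dien-1-yl]-3,4-dimethoxyphenyl}-7-methoxy-5-(methoxymethoxy)-6-(3-methylbut-2-en-1-yl)-2,3-dihydro-4H-chromen-4-one, via silyl enol ether 23 (not isolated)
Conditions: Cu(OAc)2·H2O (5 mol %), (S)-DTBM-SEGPHOS (5.5 mol %), (EtO)2MeSiH (3 equiv), toluene, 0 °C → rt; then TBAF/AcOH (1:1), THF, 0 °C
Reagents that add atoms: none
Why: Copper hydride asymmetric conjugate reduction (1,4-hydrosilylation) of the chromone enone: the bisphosphine-bound CuH adds hydride to C2, and the copper enolate is trapped by the silane as silyl enol ether 23, which cannot be reduced further and cannot expel the ring oxygen. C2 is set by the chiral ligand, which should direct hydride to the Re face of C2 to give the S configuration; unactivated trisubstituted alkenes are not hydrocuprated. Buffered fluoride then releases the ketone without a free enolate that could open ring C.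

Step 12
Reactants: 24 (2S)-2-{2-[(2E)-3,7-dimethylocta-2,6-dien-1-yl]-3,4-dimethoxyphenyl}-7-methoxy-5-(methoxymethoxy)-6-(3-methylbut-2-en-1-yl)-2,3-dihydro-4H-chromen-4-one
Product: 25 (2S)-2-{2-[(2E)-3,7-dimethylocta-2,6-dien-1-yl]-3,4-dimethoxyphenyl}-5-hydroxy-7-methoxy-6-(3-methylbut-2-en-1-yl)-2,3-dihydro-4H-chromen-4-one (CNP0112088.1)
Conditions: 3 M aq. HCl/MeOH (1:10), 0 °C → rt
Reagents that add atoms: none
Why: Acid-catalysed methanolysis of the methoxymethyl acetal; the ether is peri to the C4 carbonyl, which assists its departure and hydrogen-bonds the freed phenol, so dilute acid at room temperature should suffice and should leave the alkenes and C2 unchanged.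

## Compound list

1 | 5-methoxybenzene-1,3-diol (5-methoxyresorcinol) | COc1cc(O)cc(O)c1 | starting material
2 | 3-methoxy-5-[tri(propan-2-yl)silyloxy]phenol | COc1cc(O)cc(O[Si](C(C)C)(C(C)C)C(C)C)c1 | intermediate
3 | [3-methoxy-5-(methoxymethoxy)phenoxy]tri(propan-2-yl)silane | COCOc1cc(OC)cc(O[Si](C(C)C)(C(C)C)C(C)C)c1 | intermediate
4 | 1-bromo-3-methylbut-2-ene (prenyl bromide) | CC(C)=CCBr | starting material
5 | {2-methoxy-6-(methoxymethoxy)-4-[tri(propan-2-yl)silyloxy]phenyl}lithium (formed in the flask) | COCOc1cc(O[Si](C(C)C)(C(C)C)C(C)C)cc(OC)c1[Li] | intermediate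
6 | [3-methoxy-5-(methoxymethoxy)-4-(3-methylbut-2-en-1-yl)phenoxy]tri(propan-2-yl)silane | COCOc1cc(O[Si](C(C)C)(C(C)C)C(C)C)cc(OC)c1CC=C(C)C | intermediate
7 | 3-methoxy-5-(methoxymethoxy)-4-(3-methylbut-2-en-1-yl)phenol | COCOc1cc(O)cc(OC)c1CC=C(C)C | intermediate
8 | 1-(1-ethoxyethoxy)-3-methoxy-5-(methoxymethoxy)-4-(3-methylbut-2-en-1-yl)benzene (racemic at the acetal carbon) | CCOC(C)Oc1cc(OC)c(CC=C(C)C)c(OCOC)c1 | intermediate
9 | [2-(1-ethoxyethoxy)-4-methoxy-6-(methoxymethoxy)-5-(3-methylbut-2-en-1-yl)phenyl]lithium (formed in the flask) | CCOC(C)Oc1cc(OC)c(CC=C(C)C)c(OCOC)c1[Li] | intermediate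
10 | 1-(1-ethoxyethoxy)-2-iodo-5-methoxy-3-(methoxymethoxy)-4-(3-methylbut-2-en-1-yl)benzene (racemic at the acetal carbon) | CCOC(C)Oc1cc(OC)c(CC=C(C)C)c(OCOC)c1I | intermediate
11 | 2-iodo-5-methoxy-3-(methoxymethoxy)-4-(3-methylbut-2-en-1-yl)phenol | Oc1cc(OC)c(CC=C(C)C)c(OCOC)c1I | intermediate
12 | 3,4-dimethoxybenzaldehyde (veratraldehyde) | COc1ccc(C=O)cc1OC | starting material
13 | (2E)-1-bromo-3,7-dimethylocta-2,6-diene (geranyl bromide) | CC(C)=CCC/C(C)=C/CBr | starting material
14 | lithium (3,4-dimethoxyphenyl){[2-(dimethylamino)ethyl](methyl)amino}methanolate (formed in the flask, racemic) | COc1ccc(C(O[Li])N(C)CCN(C)C)cc1OC | intermediate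
15 | ring C2-lithio derivative of 14 (formed in the flask) | COc1ccc(C(O[Li])N(C)CCN(C)C)c([Li])c1OC | intermediate
16 | lithium {2-[(2E)-3,7-dimethylocta-2,6-dien-1-yl]-3,4-dimethoxyphenyl}{[2-(dimethylamino)ethyl](methyl)amino}methanolate (formed in the flask) | COc1ccc(C(O[Li])N(C)CCN(C)C)c(C/C=C(\C)CCC=C(C)C)c1OC | intermediate
17 | 2-[(2E)-3,7-dimethylocta-2,6-dien-1-yl]-3,4-dimethoxybenzaldehyde | COc1ccc(C=O)c(C/C=C(\C)CCC=C(C)C)c1OC | intermediate
18 | 2-[(2E)-3,7-dimethylocta-2,6-dien-1-yl]-1-ethynyl-3,4-dimethoxybenzene | C#Cc1ccc(OC)c(OC)c1C/C=C(\C)CCC=C(C)C | intermediate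
19 | carbon monoxide | [C-]#[O+] | starting material
20 | 3-{2-[(2E)-3,7-dimethylocta-2,6-dien-1-yl]-3,4-dimethoxyphenyl}-1-[2-hydroxy-4-methoxy-6-(methoxymethoxy)-5-(3-methylbut-2-en-1-yl)phenyl]prop-2-yn-1-one (formed in the flask) | COCOc1c(CC=C(C)C)c(OC)cc(O)c1C(=O)C#Cc1ccc(OC)c(OC)c1C/C=C(\C)CCC=C(C)C | intermediate
21 | 3-(diethylamino)-3-{2-[(2E)-3,7-dimethylocta-2,6-dien-1-yl]-3,4-dimethoxyphenyl}-1-[2-hydroxy-4-methoxy-6-(methoxymethoxy)-5-(3-methylbut-2-en-1-yl)phenyl]prop-2-en-1-one (formed in the flask; enamine geometry not defined, lost on cyclisation) | COCOc1c(CC=C(C)C)c(OC)cc(O)c1C(=O)C=C(N(CC)CC)c1ccc(OC)c(OC)c1C/C=C(\C)CCC=C(C)C | intermediate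
22 | 2-{2-[(2E)-3,7-dimethylocta-2,6-dien-1-yl]-3,4-dimethoxyphenyl}-7-methoxy-5-(methoxymethoxy)-6-(3-methylbut-2-en-1-yl)-4H-chromen-4-one | COCOc1c(CC=C(C)C)c(OC)cc2oc(-c3ccc(OC)c(OC)c3C/C=C(\C)CCC=C(C)C)cc(=O)c12 | intermediate
23 | (2S)-4-[diethoxy(methyl)silyloxy]-2-{2-[(2E)-3,7-dimethylocta-2,6-dien-1-yl]-3,4-dimethoxyphenyl}-7-methoxy-5-(methoxymethoxy)-6-(3-methylbut-2-en-1-yl)-2H-chromene (formed in the flask) | COCOc1c(CC=C(C)C)c(OC)cc2c1C(O[Si](C)(OCC)OCC)=C[C@@H](c1ccc(OC)c(OC)c1C/C=C(\C)CCC=C(C)C)O2 | intermediate
24 | (2S)-2-{2-[(2E)-3,7-dimethylocta-2,6-dien-1-yl]-3,4-dimethoxyphenyl}-7-methoxy-5-(methoxymethoxy)-6-(3-methylbut-2-en-1-yl)-2,3-dihydro-4H-chromen-4-one | COCOc1c(CC=C(C)C)c(OC)cc2c1C(=O)C[C@@H](c1ccc(OC)c(OC)c1C/C=C(\C)CCC=C(C)C)O2 | intermediate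
25 | (2S)-2-{2-[(2E)-3,7-dimethylocta-2,6-dien-1-yl]-3,4-dimethoxyphenyl}-5-hydroxy-7-methoxy-6-(3-methylbut-2-en-1-yl)-2,3-dihydro-4H-chromen-4-one | COc1cc2c(c(O)c1CC=C(C)C)C(=O)C[C@@H](c1ccc(OC)c(OC)c1C/C=C(\C)CCC=C(C)C)O2 | target

## Step count and risk

Total step count: 12 steps. Longest linear sequence: 10 steps (steps 1–7, then 10, 11 and 12); the ring B branch contributes steps 8 and 9.

Least certain steps:

Step 10 (key step). The most likely failures are three. Alkyne coupling may occur before carbon monoxide insertion and lead on to a 2-arylbenzofuran. The amine may capture the aroylpalladium intermediate. Oxidative addition into the crowded, very electron-rich C–I bond may simply be slow. The fallback makes the same three bonds without palladium and without gas. It sets out from acetal 8: lithiation exactly as in step 6, but quenching aryllithium 9 with DMF, gives 2-(1-ethoxyethoxy)-4-methoxy-6-(methoxymethoxy)-5-(3-methylbut-2-en-1-yl)benzaldehyde F1. Alkyne 18, deprotonated with n-BuLi at −78 °C, adds to F1 to give the propargylic alcohol F2, which MnO2 in CH2Cl2 oxidises to the protected ynone F3. PPTS in MeOH removes the 1-ethoxyethyl group to give ynone 20, and Et2NH in EtOH takes it through enaminone 21 to flavone 22, where the route is rejoined.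

Step 11. The ortho-geranyl aryl group is twisted out of the enone plane and crowds C2, so hydride delivery may be slow and the two faces may be poorly distinguished. Slow trapping of the copper enolate would in addition allow expulsion of the ring oxygen (ring opening) or reduction of the ketone. The fallback separates reduction from stereocontrol. It sets out from 22: conjugate reduction with the same copper hydride system but an achiral ligand (Cu(OAc)2·H2O, 1,2-bis(diphenylphosphino)benzene, (EtO)2MeSiH, then buffered fluoride) gives the racemic flavanone F4. Kinetic resolution by asymmetric transfer hydrogenation (RuCl(p-cymene)[(R,R)-TsDPEN], HCO2H/Et3N, rt, stopped near half conversion) should reduce the (R)-ketone to the (2R,4R)-cis-flavan-4-ol F5 and leave the (S)-ketone, which is 24. If the catalyst sense is the reverse, the (S,S)-ligand is used.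

Step 8. Metalation may be incomplete or may stray to another ring position, and the excess alkyllithium needed for it consumes part of 13 and complicates the copper chemistry. The fallback fixes the position by a halogen. It sets out from geranyl bromide 13 and uses commercial 2-bromo-3,4-dimethoxybenzaldehyde F6 in place of 12. F6 is converted into its dimethyl acetal F7 (HC(OMe)3, p-TsOH, MeOH). Bromine–lithium exchange (n-BuLi, THF, −78 °C), transmetalation with CuBr·SMe2 and addition of 13 give the geranylated acetal F8, and PPTS in wet acetone returns aldehyde 17.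

Step 12. Acid may protonate the prenyl alkene next to the freed C5 hydroxyl and so start cyclisation to a chroman, or may erode C2 through reversible opening of ring C. The fallback moves the acid step to the flavone, which has no stereocentre, and ends with fluoride. It sets out from 22: ZnBr2 and n-PrSH in CH2Cl2 at 0 °C remove the methoxymethyl group to give the 5-hydroxyflavone F9, and TBSOTf with 2,6-lutidine gives the silyl ether F10. Copper hydride reduction as in step 11 gives the doubly silylated (2S)-enol ether F11, and the buffered fluoride work-up (TBAF/AcOH) cleaves both silyl groups to give 25 directly.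

## Further compounds

F1 | step 10 | 2-(1-ethoxyethoxy)-4-methoxy-6-(methoxymethoxy)-5-(3-methylbut-2-en-1-yl)benzaldehyde | CCOC(C)Oc1cc(OC)c(CC=C(C)C)c(OCOC)c1C=O
F2 | step 10 | 3-{2-[(2E)-3,7-dimethylocta-2,6-dien-1-yl]-3,4-dimethoxyphenyl}-1-[2-(1-ethoxyethoxy)-4-methoxy-6-(methoxymethoxy)-5-(3-methylbut-2-en-1-yl)phenyl]prop-2-yn-1-ol | CCOC(C)Oc1cc(OC)c(CC=C(C)C)c(OCOC)c1C(O)C#Cc1ccc(OC)c(OC)c1C/C=C(\C)CCC=C(C)C
F3 | step 10 | 3-{2-[(2E)-3,7-dimethylocta-2,6-dien-1-yl]-3,4-dimethoxyphenyl}-1-[2-(1-ethoxyethoxy)-4-methoxy-6-(methoxymethoxy)-5-(3-methylbut-2-en-1-yl)phenyl]prop-2-yn-1-one | CCOC(C)Oc1cc(OC)c(CC=C(C)C)c(OCOC)c1C(=O)C#Cc1ccc(OC)c(OC)c1C/C=C(\C)CCC=C(C)C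
F4 | step 11 | racemic 2-{2-[(2E)-3,7-dimethylocta-2,6-dien-1-yl]-3,4-dimethoxyphenyl}-7-methoxy-5-(methoxymethoxy)-6-(3-methylbut-2-en-1-yl)-2,3-dihydro-4H-chromen-4-one | COCOc1c(CC=C(C)C)c(OC)cc2c1C(=O)CC(c1ccc(OC)c(OC)c1C/C=C(\C)CCC=C(C)C)O2
F5 | step 11 | (2R,4R)-2-{2-[(2E)-3,7-dimethylocta-2,6-dien-1-yl]-3,4-dimethoxyphenyl}-7-methoxy-5-(methoxymethoxy)-6-(3-methylbut-2-en-1-yl)-3,4-dihydro-2H-chromen-4-ol (2,4-cis) | COCOc1c(CC=C(C)C)c(OC)cc2c1[C@H](O)C[C@H](c1ccc(OC)c(OC)c1C/C=C(\C)CCC=C(C)C)O2
F6 | step 8 | 2-bromo-3,4-dimethoxybenzaldehyde | COc1ccc(C=O)c(Br)c1OC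
F7 | step 8 | 2-bromo-1-(dimethoxymethyl)-3,4-dimethoxybenzene | COc1ccc(C(OC)OC)c(Br)c1OC
F8 | step 8 | 1-(dimethoxymethyl)-2-[(2E)-3,7-dimethylocta-2,6-dien-1-yl]-3,4-dimethoxybenzene | COc1ccc(C(OC)OC)c(C/C=C(\C)CCC=C(C)C)c1OC
F9 | step 12 | 2-{2-[(2E)-3,7-dimethylocta-2,6-dien-1-yl]-3,4-dimethoxyphenyl}-5-hydroxy-7-methoxy-6-(3-methylbut-2-en-1-yl)-4H-chromen-4-one | COc1cc2oc(-c3ccc(OC)c(OC)c3C/C=C(\C)CCC=C(C)C)cc(=O)c2c(O)c1CC=C(C)C
F10 | step 12 | 5-[tert-butyl(dimethyl)silyloxy]-2-{2-[(2E)-3,7-dimethylocta-2,6-dien-1-yl]-3,4-dimethoxyphenyl}-7-methoxy-6-(3-methylbut-2-en-1-yl)-4H-chromen-4-one | COc1cc2oc(-c3ccc(OC)c(OC)c3C/C=C(\C)CCC=C(C)C)cc(=O)c2c(O[Si](C)(C)C(C)(C)C)c1CC=C(C)C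
F11 | step 12 | (2S)-5-[tert-butyl(dimethyl)silyloxy]-4-[diethoxy(methyl)silyloxy]-2-{2-[(2E)-3,7-dimethylocta-2,6-dien-1-yl]-3,4-dimethoxyphenyl}-7-methoxy-6-(3-methylbut-2-en-1-yl)-2H-chromene | COc1cc2c(c(O[Si](C)(C)C(C)(C)C)c1CC=C(C)C)C(O[Si](C)(OCC)OCC)=C[C@@H](c1ccc(OC)c(OC)c1C/C=C(\C)CCC=C(C)C)O2
A1 | alternative 1 | (αS,βR)-epoxide of the 2′-fluorochalcone: [(2S,3R)-3-{2-[(2E)-3,7-dimethylocta-2,6-dien-1-yl]-3,4-dimethoxyphenyl}oxiran-2-yl][6-fluoro-4-methoxy-2-(methoxymethoxy)-3-(3-methylbut-2-en-1-yl)phenyl]methanone | COCOc1c(CC=C(C)C)c(OC)cc(F)c1C(=O)[C@H]1O[C@@H]1c1ccc(OC)c(OC)c1C/C=C(\C)CCC=C(C)C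
A2 | alternative 1 | (2E)-3-{2-[(2E)-3,7-dimethylocta-2,6-dien-1-yl]-3,4-dimethoxyphenyl}-1-[6-fluoro-4-methoxy-2-(methoxymethoxy)-3-(3-methylbut-2-en-1-yl)phenyl]prop-2-en-1-one | COCOc1c(CC=C(C)C)c(OC)cc(F)c1C(=O)/C=C/c1ccc(OC)c(OC)c1C/C=C(\C)CCC=C(C)C
A3 | alternative 2 | (2S)-2-{2-[(2E)-3,7-dimethylocta-2,6-dien-1-yl]-3,4-dimethoxyphenyl}-5,7-dihydroxy-6-(3-methylbut-2-en-1-yl)-2,3-dihydro-4H-chromen-4-one | Oc1cc2c(c(O)c1CC=C(C)C)C(=O)C[C@@H](c1ccc(OC)c(OC)c1C/C=C(\C)CCC=C(C)C)O2
A4 | alternative 2 | methyl 2-(3-methylbut-2-en-1-yl)-3-oxo-4-[(2S)-2-{2-[(2E)-3,7-dimethylocta-2,6-dien-1-yl]-3,4-dimethoxyphenyl}-4-oxo-3,4-dihydro-2H-pyran-6-yl]butanoate | COC(=O)C(CC=C(C)C)C(=O)CC1=CC(=O)C[C@@H](c2ccc(OC)c(OC)c2C/C=C(\C)CCC=C(C)C)O1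
A5 | alternative 3 | (2S,4S)-2-{2-[(2E)-3,7-dimethylocta-2,6-dien-1-yl]-3,4-dimethoxyphenyl}-4,7-dimethoxy-5-(methoxymethoxy)-6-(3-methylbut-2-en-1-yl)-3,4-dihydro-2H-chromene (2,4-cis) | COCOc1c(CC=C(C)C)c(OC)cc2c1[C@@H](OC)C[C@@H](c1ccc(OC)c(OC)c1C/C=C(\C)CCC=C(C)C)O2
A6 | alternative 3 | 2-hydroxy-4-methoxy-6-(methoxymethoxy)-5-(3-methylbut-2-en-1-yl)benzaldehyde | COCOc1c(CC=C(C)C)c(OC)cc(O)c1C=O
A7 | alternative 3 | 2-[(2E)-3,7-dimethylocta-2,6-dien-1-yl]-1-ethenyl-3,4-dimethoxybenzene | C=Cc1ccc(OC)c(OC)c1C/C=C(\C)CCC=C(C)C
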